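## Analysis of the target

Exotimarin H (12) is a coumarin: a benzene ring (C4a, C5, C6, C7, C8, C8a) fused to an α-pyranone ring (O1, C2, C3, C4), with a methoxy group on C7 and an acyl side chain on C8. In the side chain C1' is an aryl ketone, C2' is an alkene carbon bearing a 3-methylbutanoyloxy group, and C3' carries two methyl groups, so the chain is the enol ester of a 1,2-diketone. There is no stereocentre, and because the two substituents on C3' are identical the C2'=C3' bond has no geometry to control. The sensitive groups are the enol ester (an acyl donor towards nucleophiles, cleaved by base), the lactone (opened by hydroxide, alkoxide or hard organometallic reagents) and the C3=C4 bond (a conjugate acceptor). The difficulty lies in two places. C8 sits between the oxygen-bearing carbons C7 and C8a, so the benzene ring is 1,2,3,4-tetrasubstituted and crowded at the point of attachment; and C1' and C2' are both carbonyl-level, electrophilic carbons, so the bond between them cannot be made with normal polarity. The strategy rests on the fact that only C3' can carry an enolisable hydrogen: the C1'–C2' diketone has a single enolate, with oxygen on C2' and the double bond to C3', and 12 is its O-acyl derivative. That same enolate results when a nucleophilic C1' adds to the central carbon of a ketene that brings C2', C3' and both methyl groups.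

## Retrosynthetic reasoning

**12 ⇒ 11.** No skeletal bond is cut; the C1' ketone of 12 is traced back to the 1,3-dithiane of 11. This mask is what allows C1' to act as a nucleophile one step earlier, and it keeps C1' unreactive while the enol ester is made. The forward reaction has to hydrolyse an S,S-acetal under neutral conditions, because the enol ester next to it tolerates neither acid nor base.

**11 ⇒ 5 + 7 + 8.** The C1'–C2' bond and the enol O–acyl bond are cut together. C1'–C2' is the only side-chain bond that joins two functionalised carbons. Cutting C8–C1' instead would need an aryl nucleophile or a Friedel–Crafts acylation at the most hindered ring position, next to a lactone. The cut gives three simple pieces: dithiane 5 as the C1' donor, ketene 7 as C2'/C3' with both methyl groups, and acid chloride 8 as the ester acyl group. Forward, 5 must be metalated at the dithiane carbon (9) without damage to the lactone, 9 must add once to the central carbon of 7 to give enolate 10, and 10 must be acylated on oxygen by 8. The enolate is formed regiospecifically by bond formation, so no free diketone is ever handled.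

**7 ⇒ 6.** The ketene is traced back to its head-to-tail dimer 6, in which two molecules of 7 are joined through two ring C–C bonds. Forward, a thermal [2+2] cycloreversion breaks these two bonds, and each molecule of 6 supplies two molecules of 7. This gives a ketene free of salts, protons and acylating impurities, which the carbanion of the key step requires.

**5 ⇒ 3 + 4.** The two C–S bonds are cut, leading to aldehyde 3 and dithiol 4. The forward reaction is a dithioacetalisation that must leave the lactone and the C3=C4 bond alone.

**3 ⇒ 2 ⇒ 1.** The O–CH3 bond is cut first, then the C8–CHO bond. Coumarin 1 is commercial and already holds the ring system and the C7 oxygen. Its free hydroxyl directs an electrophile to C8, the ortho position with the higher double-bond character to C7. The forward sequence is therefore a Duff-type ortho-formylation followed by O-methylation, in that order, so that the phenol can direct.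

## Alternatives that were turned down

**Alternative 1:** The benzene ring is disconnected at C8–C8a, C6–C7 and C4a–C8a.
- Forward key step (Danheiser benzannulation): irradiation of (E)-1-diazo-5,5-dimethoxypent-3-en-2-one A2 triggers a Wolff rearrangement to a vinylketene. This combines with (E)-1-methoxy-5-methylhex-3-en-1-yne A3 by [2+2] cycloaddition, four-electron ring opening and six-electron electrocyclisation, giving 6-(dimethoxymethyl)-3-methoxy-2-[(E)-3-methylbut-1-en-1-yl]phenol A1.
- For: the substitution pattern is fixed by the mechanism (ketene carbon becomes C8a, the alkyne carbon with the chain becomes C8, the methoxy-bearing carbon C7). There is no C6/C8 question, and no strong base is used near a lactone.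
- Against: it builds a benzene ring that 1 supplies ready-made. A2 and A3 are labile and each needs several steps. A1 still lacks the pyranone, and its side chain is an alkene that needs dihydroxylation, oxidation and enol acylation.
- Comparison: stronger on arene regiocontrol, but at least twice as long. The chosen route buys the ring system and puts its effort into the C1'–C2' bond at the final oxidation level.

**Alternative 2:** The pyranone is disconnected at C4–C4a.
- Forward key step: 3-methoxy-2-(3-methylbutanoyl)phenyl prop-2-ynoate A5 is treated with Pd(OAc)2 A6 (divalent palladium) in trifluoroacetic acid A7. The arene carbon para to the methoxy group adds to the terminal alkyne carbon in a 6-endo hydroarylation, giving 7-methoxy-8-(3-methylbutanoyl)-2H-chromen-2-one A4.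
- For: this is a known reaction type for aryl propiolates of electron-rich phenols. The cyclisation site is the only free position ortho to the ester oxygen and is activated by the para methoxy group. No umpolung or strong base is needed.
- Against: the ring formed is already present in 1. A5 comes from the ortho-acyl phenol A8, which needs its own regiocontrolled synthesis. The acyl group deactivates the arene, and the activated aryl ester may undergo acidolysis in A7. A4 has C2' as a CH2 group, so a Riley-type oxidation next to the coumarin alkene and an enol acylation through the free diketone must follow.
- Comparison: stronger on precedent, since every step is a known reaction, and not shorter. The chosen route delivers C2' at the right oxidation level from the ketene and needs no late oxidation.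

**Alternative 3:** C8–C1' and C8a–O1 are disconnected across an aryne.
- Forward key step: CsF A12 releases 3-methoxybenzyne A9 from 3-methoxy-2-(trimethylsilyl)phenyl trifluoromethanesulfonate A10. The carboxylate of 3-methylbutanoic acid A11 adds through oxygen to the aryne carbon remote from the methoxy group. The aryl anion next to the methoxy group attacks the acyl carbon and the four-membered intermediate opens, giving 1-(2-hydroxy-6-methoxyphenyl)-3-methylbutan-1-one A8.
- For: the contiguous oxygen/acyl/oxygen pattern is set in one mild step, with regiochemistry from the inductive effect of the methoxy group.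
- Against: simple O-arylation and protonation of the aryl anion compete. A8 has neither the pyranone carbons nor the C2' oxygen, so annulation (for example via A5 and A4), oxidation and enol acylation must follow. A10 is costly.
- Comparison: combined with the cyclisation of Alternative 2 it would reach 12 in about as many steps as the chosen route and on known reaction types. It is therefore equal on length and stronger on precedent. The chosen route offers instead a cheap starting coumarin, a ring system that is bought and not built, and a side chain installed in one operation with the enolate regiochemistry fixed by the bond that is formed.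

Key step: step 5

Remark on the chemistry: dimethylketene (7) is made by cracking its commercial dimer 6 and not by amine dehydrochlorination of 2-methylpropanoyl chloride. Ammonium salt and unreacted acid chloride carried along with the ketene would protonate or acylate the carbanion of step 5. Each molecule of 6 delivers two molecules of 7.

## Route

Step 1
Reactants: 1 7-hydroxy-2H-chromen-2-one (umbelliferone)
Product: 2 7-hydroxy-2-oxo-2H-chromene-8-carbaldehyde
Conditions: hexamethylenetetramine, CF3CO2H, reflux; then H2O, 60 °C
Reagents that add atoms: hexamethylenetetramine, C1N2CN3CN1CN(C2)C3; water, O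
Why: Duff formylation: the iminium ion from protonated hexamethylenetetramine substitutes the phenol ortho to the hydroxyl, at C8 and not C6 because the C7–C8 bond has the higher double-bond character (as C1 of 2-naphthol); internal hydride transfer and hydrolysis then release the aldehyde.

Step 2
Reactants: 2 7-hydroxy-2-oxo-2H-chromene-8-carbaldehyde
Product: 3 7-methoxy-2-oxo-2H-chromene-8-carbaldehyde
Conditions: MeI, K2CO3, DMF, rt
Reagents that add atoms: iodomethane, CI
Why: Williamson ether synthesis (SN2 of the phenoxide on iodomethane); carbonate in DMF is too weak to open the lactone and the aldehyde has no α-hydrogen.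

Step 3
Reactants: 3 7-methoxy-2-oxo-2H-chromene-8-carbaldehyde; 4 propane-1,3-dithiol
Product: 5 8-(1,3-dithian-2-yl)-7-methoxy-2H-chromen-2-one
Conditions: BF3·OEt2 (0.3 equiv), CH2Cl2, 0 °C → rt
Reagents that add atoms: none
Why: Lewis acid-catalysed dithioacetalisation of the aldehyde; the lactone carbonyl is far less electrophilic and the conjugated C3=C4 bond of a coumarin is a poor thiol acceptor under acid.

Step 4
Reactants: 6 2,2,4,4-tetramethylcyclobutane-1,3-dione
Product: 7 dimethylketene (2-methylprop-1-en-1-one)
Conditions: 600 °C, quartz tube, N2 flow; trap at −78 °C; taken up in THF under Ar, used at once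
Reagents that add atoms: none
Why: Thermal [2+2] cycloreversion of the ketene dimer breaks both ring C–C bonds between the carbonyl and quaternary carbons and gives two molecules of 7 per molecule of 6 and nothing else, so the ketene arrives free of salts, acid and acid chloride; it is kept cold and under argon because it re-dimerises and forms peroxides with oxygen.

Step 5
Reactants: 5 8-(1,3-dithian-2-yl)-7-methoxy-2H-chromen-2-one; 7 dimethylketene; 8 3-methylbutanoyl chloride
Product: 11 1-[2-(7-methoxy-2-oxo-2H-chromen-8-yl)-1,3-dithian-2-yl]-2-methylprop-1-en-1-yl 3-methylbutanoate, via lithiated dithiane 9 (not isolated), via lithium enolate 10 (not isolated)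
Conditions: LiN(iPr)2 (1.05 equiv), THF, −78 °C; 7 (1.1 equiv, THF, slow addition), −78 °C; 8 (1.3 equiv), −78 → 0 °C
Reagents that add atoms: none
Why: Proposed new method: lithium diisopropylamide removes the benzylic C–H of 5 that is flanked by two sulfur atoms, giving carbanion 9; the amide is basic enough for a 2-aryl-1,3-dithiane but too hindered to add to the lactone carbonyl, which n-butyllithium would open, and lithium amides are known to metalate 4-methylcoumarins at low temperature with the lactone intact. Carbanion 9 attacks the sp carbon of ketene 7 in the plane of the ketene substituents, so the C1'–C2' bond forms and the charge ends on oxygen as enolate 10, whose double bond can only lie between C2' and C3'. Acid chloride 8 then acylates 10 on oxygen, because C-acylation would have to build a quaternary C3' next to the quaternary dithiane carbon. The closest known reaction types are the Corey–Seebach acylation of 2-lithio-1,3-dithianes and the addition of organolithium reagents to ketenes with trapping of the enolate on oxygen as silyl enol ether or enol ester; a dithiane anion, a ketene and an acylating agent have not been combined in this way. No ring is closed and no stereocentre is formed, and the two identical methyl groups on C3' leave no alkene geometry to control. Three selectivities are needed: deprotonation instead of attack on the lactone or on C4 (secured by the hindered base at −78 °C); one molecule of 7 per carbanion instead of enolate-initiated oligomerisation (secured by slow addition of close to one equivalent and by the shielding of 10 between the dithiane and the two methyl groups); and O- over C-acylation (secured by full substitution at C3').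

Step 6
Reactants: 11 1-[2-(7-methoxy-2-oxo-2H-chromen-8-yl)-1,3-dithian-2-yl]-2-methylprop-1-en-1-yl 3-methylbutanoate
Product: 12 Exotimarin H (1-(7-methoxy-2-oxo-2H-chromen-8-yl)-3-methyl-1-oxobut-2-en-2-yl 3-methylbutanoate)
Conditions: MeI (excess), CaCO3, MeCN/H2O (9:1), 45 °C
Reagents that add atoms: water, O
Why: Alkylative dithiane hydrolysis: S-methylation turns sulfur into a leaving group, water captures the thionium ion at C1', and a second methylation releases the ketone; CaCO3 keeps the medium neutral so that neither the enol ester nor the lactone is solvolysed, and iodomethane attacks neither alkene.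

## Compound list

1 | 7-hydroxy-2H-chromen-2-one (umbelliferone) | O=c1ccc2ccc(O)cc2o1 | starting material
2 | 7-hydroxy-2-oxo-2H-chromene-8-carbaldehyde | Oc1ccc2ccc(=O)oc2c1C=O | intermediate
3 | 7-methoxy-2-oxo-2H-chromene-8-carbaldehyde | COc1ccc2ccc(=O)oc2c1C=O | intermediate
4 | propane-1,3-dithiol | SCCCS | starting material
5 | 8-(1,3-dithian-2-yl)-7-methoxy-2H-chromen-2-one | COc1ccc2ccc(=O)oc2c1C1SCCCS1 | intermediate
6 | 2,2,4,4-tetramethylcyclobutane-1,3-dione | CC1(C)C(=O)C(C)(C)C1=O | starting material
7 | dimethylketene (2-methylprop-1-en-1-one) | CC(C)=C=O | intermediate
8 | 3-methylbutanoyl chloride | CC(C)CC(=O)Cl | starting material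
9 | 8-(2-lithio-1,3-dithian-2-yl)-7-methoxy-2H-chromen-2-one | COc1ccc2ccc(=O)oc2c1C1([Li])SCCCS1 | intermediate
10 | lithium 1-[2-(7-methoxy-2-oxo-2H-chromen-8-yl)-1,3-dithian-2-yl]-2-methylprop-1-en-1-olate | COc1ccc2ccc(=O)oc2c1C1(SCCCS1)C(O[Li])=C(C)C | intermediate
11 | 1-[2-(7-methoxy-2-oxo-2H-chromen-8-yl)-1,3-dithian-2-yl]-2-methylprop-1-en-1-yl 3-methylbutanoate | COc1ccc2ccc(=O)oc2c1C1(SCCCS1)C(OC(=O)CC(C)C)=C(C)C | intermediate
12 | Exotimarin H (1-(7-methoxy-2-oxo-2H-chromen-8-yl)-3-methyl-1-oxobut-2-en-2-yl 3-methylbutanoate) | COc1ccc2ccc(=O)oc2c1C(=O)C(OC(=O)CC(C)C)=C(C)C | target

## Step count and least certain steps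

Total step count: 6. Longest linear sequence: 5 steps (steps 1, 2, 3, 5, 6); step 4 is a one-step branch that supplies 7.

**Step 5 (key step, proposed new method).** What may go wrong: the one-to-one match of carbanion and ketene is lost. Enolate 10, or the diisopropylamine set free on metalation, adds to further 7, so anionic oligomerisation of the ketene and amide formation run beside the wanted capture. Unreacted 9 is then acylated directly by 8. A sluggish metalation, caused by the 2,6-disubstituted aryl group being twisted out of conjugation with the carbanion, would make this worse. Fallback (known chemistry): it sets out from 5 and returns at 10. Compound 5 is metalated as before to 9 and acylated with N-methoxy-N-methyl-2-methylpropanamide (Corey–Seebach acylation) to give 1-[2-(7-methoxy-2-oxo-2H-chromen-8-yl)-1,3-dithian-2-yl]-2-methylpropan-1-one F1. F1 has a single α-hydrogen, at C3', so LiN(iPr)2 in THF at −78 °C can give only enolate 10, which is acylated with 8 to 11 as in step 5. No ketene is needed.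

**Step 6.** What may go wrong: solvolysis takes a wrong course. After S-methylation the cation at C1' is allylic through the enol ester double bond, so water may enter at C3', a methyl proton may be lost, or the ester carbonyl may bridge to C1' and migrate. The crowded quaternary carbon also slows the hydrolysis enough for the enol ester to be cleaved first. Fallback: it sets out from 3 and returns at 12, and uses no dithiane and no carbanion at C1'. Wittig reaction of 3 with (2-methylpropylidene)triphenylphosphorane F2, made from (2-methylpropyl)triphenylphosphonium bromide and NaN(SiMe3)2 in THF, gives 7-methoxy-8-[(Z)-3-methylbut-1-en-1-yl]-2H-chromen-2-one F3. Dihydroxylation with catalytic OsO4 and N-methylmorpholine N-oxide in aqueous acetone, selective for the electron-richer alkene, gives 8-(1,2-dihydroxy-3-methylbutyl)-7-methoxy-2H-chromen-2-one F4. Swern oxidation of both hydroxyl groups gives 1-(7-methoxy-2-oxo-2H-chromen-8-yl)-3-methylbutane-1,2-dione F5. LiN(SiMe3)2 in THF at −78 °C then removes the only α-hydrogen to give lithium 1-(7-methoxy-2-oxo-2H-chromen-8-yl)-3-methyl-1-oxobut-2-en-2-olate F6, which 8 acylates on oxygen to 12.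

**Step 1.** What may go wrong: low conversion and over-condensation. The pyranone deactivates the phenol, and the benzylamine and iminium intermediates may alkylate a second molecule of 1 or formylate C6 as well. Fallback: it sets out from 1 and returns at 3, and the carbon is brought in by cross-coupling instead of electrophilic formylation. Iodination of 1 with I2 and KI in aqueous ammonia gives 7-hydroxy-8-iodo-2H-chromen-2-one F7. Methylation with MeI and K2CO3 in DMF gives 8-iodo-7-methoxy-2H-chromen-2-one F8. Reductive carbonylation of F8 with CO, HCO2Na and catalytic PdCl2(PPh3)2 in DMF at 100 °C gives 3.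

## Further compounds

F1 | step 5 | 1-[2-(7-methoxy-2-oxo-2H-chromen-8-yl)-1,3-dithian-2-yl]-2-methylpropan-1-one | COc1ccc2ccc(=O)oc2c1C1(SCCCS1)C(=O)C(C)C
F2 | step 6 | (2-methylpropylidene)triphenylphosphorane | CC(C)C=P(c1ccccc1)(c1ccccc1)c1ccccc1
F3 | step 6 | 7-methoxy-8-[(Z)-3-methylbut-1-en-1-yl]-2H-chromen-2-one (Z isomer expected to predominate) | COc1ccc2ccc(=O)oc2c1/C=C\C(C)C
F4 | step 6 | 8-(1,2-dihydroxy-3-methylbutyl)-7-methoxy-2H-chromen-2-one (racemic diastereomer mixture, both centres removed in the next step) | COc1ccc2ccc(=O)oc2c1C(O)C(O)C(C)C
F5 | step 6 | 1-(7-methoxy-2-oxo-2H-chromen-8-yl)-3-methylbutane-1,2-dione | COc1ccc2ccc(=O)oc2c1C(=O)C(=O)C(C)C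
F6 | step 6 | lithium 1-(7-methoxy-2-oxo-2H-chromen-8-yl)-3-methyl-1-oxobut-2-en-2-olate | COc1ccc2ccc(=O)oc2c1C(=O)C(O[Li])=C(C)C
F7 | step 1 | 7-hydroxy-8-iodo-2H-chromen-2-one | Oc1ccc2ccc(=O)oc2c1I
F8 | step 1 | 8-iodo-7-methoxy-2H-chromen-2-one | COc1ccc2ccc(=O)oc2c1I
A1 | alternative 1 | 6-(dimethoxymethyl)-3-methoxy-2-[(E)-3-methylbut-1-en-1-yl]phenol | COc1ccc(C(OC)OC)c(O)c1/C=C/C(C)C
A2 | alternative 1 | (E)-1-diazo-5,5-dimethoxypent-3-en-2-one | COC(OC)/C=C/C(=O)C=[N+]=[N-]
A3 | alternative 1 | (E)-1-methoxy-5-methylhex-3-en-1-yne | COC#C/C=C/C(C)C
A4 | alternative 2 | 7-methoxy-8-(3-methylbutanoyl)-2H-chromen-2-one | COc1ccc2ccc(=O)oc2c1C(=O)CC(C)C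
A5 | alternative 2 | 3-methoxy-2-(3-methylbutanoyl)phenyl prop-2-ynoate | C#CC(=O)Oc1cccc(OC)c1C(=O)CC(C)C
A6 | alternative 2 | palladium diacetate | CC(=O)[O-].CC(=O)[O-].[Pd+2]
A7 | alternative 2 | trifluoroacetic acid | OC(=O)C(F)(F)F
A8 | alternative 3 | 1-(2-hydroxy-6-methoxyphenyl)-3-methylbutan-1-one | COc1cccc(O)c1C(=O)CC(C)C
A9 | alternative 3 | 3-methoxybenzyne (1,2-didehydro-3-methoxybenzene) | COC1=CC=CC#C1
A10 | alternative 3 | 3-methoxy-2-(trimethylsilyl)phenyl trifluoromethanesulfonate | COc1cccc(OS(=O)(=O)C(F)(F)F)c1[Si](C)(C)C
A11 | alternative 3 | 3-methylbutanoic acid | CC(C)CC(=O)O
A12 | alternative 3 | caesium fluoride | [Cs+].[F-]
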